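**Retrosynthetic overview**
- Feature: in the upper chroman (O1, C2, C3, C4, C4a, C8a), ring A carries O1 on C8a and an oxygen on C7, ortho and para to C4a. C4 also bears the donor ring D through D5. C4 is therefore the terminus of a stabilised ortho-quinone methide, and C3–C2 with ring B is a masked arylacetic acid.
- Key disconnection: C3–C4 and O1–C2 are cut together. This gives a ring A phenol with a sulfinate leaving group on C4 and the lower isoflavan attached (fragment 1), and 2-(2-benzyloxy-4,5-dimethoxyphenyl)acetic acid (fragment 2). A chiral isothiourea joins them in a formal (4+2) annulation to the dihydrocoumarin.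
- The lactone carbon C2 is then lowered to CH2 by reduction and Mitsunobu reclosure of O1–C2, and the four benzyl ethers are removed by hydrogenolysis.
- Fragment 1: C4–D5 comes from the D5 aryllithium of a bromo isoflavan and a ring A aldehyde, followed by sulfinate exchange. The bromo isoflavan comes from an Evans benzylation (lower C3) and a Mitsunobu closure.
- Ring order: ring F (lower pyran), then ring C as lactone, then ring C again as cyclic ether. Rings A, B, D and E are bought as arenes.

Key step: step 18

Labels: the upper chroman has benzo ring A and pyran ring C; ring B sits on C3 and ring D on C4 (D1 carries the lower chroman, D2 an oxygen, D4 the methoxy group, D5 is bonded to C4); the lower chroman has benzo ring E and pyran ring F, and its stereocentre is called lower C3.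

Assumption: the annulation is taken to be kinetically cis selective, as it is with isolable ortho-quinone methides, so the catalyst antipode is chosen for C4 and C3 is corrected afterwards by base.

**Step 1**
Reactants: 1 2,4-dihydroxybenzaldehyde
Product: 2 4-benzyloxy-2-hydroxybenzaldehyde
Conditions: BnBr (1.0 equiv), NaHCO3, KI (cat), MeCN, reflux
Reagents that add atoms: benzyl bromide, BrCc1ccccc1
Why: Williamson etherification under a weak base, in which the C2 hydroxyl is locked in a hydrogen bond to the formyl oxygen and stays protonated, so only the more acidic C4 phenol is benzylated.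

**Step 2**
Reactants: 2 4-benzyloxy-2-hydroxybenzaldehyde
Product: 3 2-allyloxy-4-benzyloxybenzaldehyde
Conditions: allyl bromide, K2CO3, DMF, 50 °C
Reagents that add atoms: allyl bromide, C=CCBr
Why: Williamson etherification with a stronger base alkylates the remaining chelated phenol, and allyl is chosen because zerovalent palladium removes it later beside benzyl ethers.

**Step 3**
Reactants: 3 2-allyloxy-4-benzyloxybenzaldehyde
Product: 4 (2-allyloxy-4-benzyloxyphenyl)methanol
Conditions: NaBH4, MeOH/THF, 0 °C
Reagents that add atoms: none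
Why: Borohydride reduction of an aromatic aldehyde, to which the ethers and the terminal alkene are inert.

**Step 4**
Reactants: 4 (2-allyloxy-4-benzyloxyphenyl)methanol
Product: 5 2-allyloxy-4-benzyloxybenzyl bromide
Conditions: PBr3 (0.4 equiv), Et2O, 0 °C, used crude
Reagents that add atoms: phosphorus tribromide, BrP(Br)Br
Why: Substitution of a primary benzylic alcohol by PBr3 through its phosphite ester; the donor-rich bromide is labile, so it is taken on at once without chromatography.

**Step 5**
Reactants: 6 5-bromo-2-hydroxy-4-methoxybenzaldehyde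
Product: 7 2-benzyloxy-5-bromo-4-methoxybenzaldehyde
Conditions: BnBr, K2CO3, DMF, rt
Reagents that add atoms: benzyl bromide, BrCc1ccccc1
Why: Williamson etherification of the only phenol, with the aryl bromide that marks D5 inert.

**Step 6**
Reactants: 7 2-benzyloxy-5-bromo-4-methoxybenzaldehyde
Product: 9 2-(2-benzyloxy-5-bromo-4-methoxyphenyl)acetonitrile, via tosyl vinyl formamide 8 (not isolated)
Conditions: TosMIC, KOtBu, DME, −35 °C; then MeOH, reflux
Reagents that add atoms: p-toluenesulfonylmethyl isocyanide (TosMIC), Cc1ccc(cc1)S(=O)(=O)C[N+]#[C-]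
Why: Van Leusen reductive cyanation, in which the TosMIC anion adds to the aldehyde, the oxazoline opens to formamide 8, and methanolysis of the formyl group followed by loss of sulfinate leaves the nitrile with one more carbon.

**Step 7**
Reactants: 9 2-(2-benzyloxy-5-bromo-4-methoxyphenyl)acetonitrile
Product: 10 2-(2-benzyloxy-5-bromo-4-methoxyphenyl)acetic acid
Conditions: KOH, EtOH/H2O, reflux; then aq HCl
Reagents that add atoms: potassium hydroxide, [K+].[OH-]; water, O
Why: Alkaline hydrolysis of a nitrile through the primary amide, which the aryl bromide and the aryl ethers tolerate.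

**Step 8**
Reactants: 10 2-(2-benzyloxy-5-bromo-4-methoxyphenyl)acetic acid; 11 (R)-4-benzyloxazolidin-2-one
Product: 13 (4R)-4-benzyl-3-[2-(2-benzyloxy-5-bromo-4-methoxyphenyl)acetyl]oxazolidin-2-one, via mixed pivalic anhydride 12 (not isolated)
Conditions: t-BuCOCl, Et3N, THF, −20 °C; then LiCl, 11, −20 °C to rt
Reagents that add atoms: none
Why: N-acylation of an oxazolidinone through a mixed pivalic anhydride, in which the tert-butyl group directs the LiCl-activated carbamate to the arylacetyl carbonyl and the stereocentre of 11 is not involved.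

**Step 9**
Reactants: 13 (4R)-4-benzyl-3-[2-(2-benzyloxy-5-bromo-4-methoxyphenyl)acetyl]oxazolidin-2-one; 5 2-allyloxy-4-benzyloxybenzyl bromide
Product: 15 (4R)-4-benzyl-3-[(2R)-3-(2-allyloxy-4-benzyloxyphenyl)-2-(2-benzyloxy-5-bromo-4-methoxyphenyl)propanoyl]oxazolidin-2-one, via sodium Z enolate 14 (not isolated)
Conditions: NaN(SiMe3)2, THF, −78 °C; then 5, −78 to −30 °C
Reagents that add atoms: none
Why: Evans asymmetric alkylation, in which the C4 benzyl group of the R auxiliary covers one face of the sodium-chelated Z enolate 14, so the reactive benzylic bromide enters from the other face and sets the future lower C3 as R.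

**Step 10**
Reactants: 15 the benzylated imide
Product: 16 (2R)-3-(2-allyloxy-4-benzyloxyphenyl)-2-(2-benzyloxy-5-bromo-4-methoxyphenyl)propan-1-ol
Conditions: LiBH4, H2O (1 equiv), Et2O/THF, 0 °C
Reagents that add atoms: none
Why: Reductive cleavage of the N-acyl oxazolidinone with LiBH4, which attacks the exocyclic carbonyl faster than the benzylic alpha hydrogen can be removed, so the stereocentre is kept and the auxiliary is recovered.

**Step 11**
Reactants: 16 the allyl-protected alcohol
Product: 17 5-benzyloxy-2-[(2R)-2-(2-benzyloxy-5-bromo-4-methoxyphenyl)-3-hydroxypropyl]phenol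
Conditions: Pd(PPh3)4 (3 mol %), morpholine, THF, rt
Reagents that add atoms: none
Why: Tsuji–Trost deallylation, in which zerovalent palladium ionises the aryl allyl ether and morpholine takes up the allyl unit, while oxidative addition into the hindered and donor-rich aryl bromide is slow at room temperature.

**Step 12**
Reactants: 17 the phenol alcohol
Product: 18 (3R)-7-benzyloxy-3-(2-benzyloxy-5-bromo-4-methoxyphenyl)chroman
Conditions: PPh3, DIAD, THF, 0 °C to rt
Reagents that add atoms: none
Why: Intramolecular Mitsunobu etherification, in which the phenol displaces the activated primary alcohol in a 6-exo-tet closure of ring F and the neighbouring stereocentre takes no part.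

**Step 13**
Reactants: 18 the bromo isoflavan; 3 2-allyloxy-4-benzyloxybenzaldehyde
Product: 20 (2-allyloxy-4-benzyloxyphenyl){4-benzyloxy-5-[(3R)-7-benzyloxychroman-3-yl]-2-methoxyphenyl}methanol (both carbinol epimers), via aryllithium 19 (not isolated)
Conditions: n-BuLi, THF, −78 °C; then 3, −78 °C; H2O quench
Reagents that add atoms: none
Why: Bromine–lithium exchange, fast at −78 °C and helped by the ortho methoxy group, followed by 1,2-addition of aryllithium 19 to the aldehyde forms C4–D5; the carbinol carbon forms as both epimers, which does not matter because it becomes planar in step 18.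

**Step 14**
Reactants: 20 the diaryl carbinol
Product: 22 fragment 1: 5-benzyloxy-2-[{4-benzyloxy-5-[(3R)-7-benzyloxychroman-3-yl]-2-methoxyphenyl}(4-methylphenylsulfonyl)methyl]phenol (both sulfone epimers), via O-allyl sulfone 21 (not isolated)
Conditions: p-TolSO2H (3 equiv), CH2Cl2, 0 °C to rt; then Pd(PPh3)4 (5 mol %), rt; purified by crystallisation
Reagents that add atoms: p-toluenesulfinic acid, Cc1ccc(cc1)S(=O)O
Why: Direct SN1 substitution of a benzhydrol flanked by two donor rings with a sulfinic acid gives sulfone 21, and the excess sulfinic acid then acts as allyl acceptor in the palladium-catalysed deallylation of the aryl allyl ether; the sulfone carbon is again a mixture of epimers.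

**Step 15**
Reactants: 23 2-hydroxy-4,5-dimethoxybenzaldehyde
Product: 24 2-benzyloxy-4,5-dimethoxybenzaldehyde
Conditions: BnBr, K2CO3, DMF, rt
Reagents that add atoms: benzyl bromide, BrCc1ccccc1
Why: Williamson etherification of the only phenol.

**Step 16**
Reactants: 24 2-benzyloxy-4,5-dimethoxybenzaldehyde
Product: 26 2-(2-benzyloxy-4,5-dimethoxyphenyl)acetonitrile, via tosyl vinyl formamide 25 (not isolated)
Conditions: TosMIC, KOtBu, DME, −35 °C; then MeOH, reflux
Reagents that add atoms: p-toluenesulfonylmethyl isocyanide (TosMIC), Cc1ccc(cc1)S(=O)(=O)C[N+]#[C-]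
Why: Van Leusen reductive cyanation as in step 6, turning the formyl carbon into the benzylic CH2 that becomes C3 and adding the carbon that becomes C2.

**Step 17**
Reactants: 26 2-(2-benzyloxy-4,5-dimethoxyphenyl)acetonitrile
Product: 27 fragment 2: 2-(2-benzyloxy-4,5-dimethoxyphenyl)acetic acid
Conditions: KOH, EtOH/H2O, reflux; then aq HCl
Reagents that add atoms: potassium hydroxide, [K+].[OH-]; water, O
Why: Alkaline nitrile hydrolysis, to which the aryl ethers are inert.

**Step 18**
Reactants: 22 fragment 1; 27 fragment 2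
Product: 31 (3R,4S)-7-benzyloxy-3-(2-benzyloxy-4,5-dimethoxyphenyl)-4-{4-benzyloxy-5-[(3R)-7-benzyloxychroman-3-yl]-2-methoxyphenyl}chroman-2-one (trans lactone), via mixed pivalic anhydride 28 (not isolated), via ortho-quinone methide 29 (not isolated), via cis lactone 30 (not isolated)
Conditions: 27 (1.5 equiv), t-BuCOCl (1.5 equiv), iPr2NEt (1.5 equiv), CH2Cl2, 0 °C; then (2R,3S)-3-isopropyl-2-phenyl-3,4-dihydro-2H-benzo[4,5]thiazolo[3,2-a]pyrimidine (HyperBTM, 10 mol %), 22, iPr2NEt (3 equiv), −20 °C to rt; aq NaHCO3 wash; then DBU (0.3 equiv), CH2Cl2, rt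
Reagents that add atoms: none
Why: Acid 27 is activated as the mixed anhydride 28, which acylates the isothiourea and is deprotonated to the Z ammonium enolate held flat by a 1,5 O···S contact, while iPr2NEt expels p-toluenesulfinate from 22 to give the E ortho-quinone methide 29, and enolate carbon C3 adds to C4 so that ring A regains aromaticity. The freed phenoxide O1 then attacks the acyl ammonium carbonyl C2 in a 6-exo-trig lactonisation that closes ring C and releases the catalyst, the closest known reaction type being the isothiourea-catalysed Michael addition and lactonisation of arylacetic acids with ortho-quinone methides to 3,4-diaryl dihydrocoumarins. C4 is controlled by the catalyst: the pseudoaxial C2 phenyl group of the (2R,3S) antipode leaves one enolate face open, and the bulky isothiouronium unit stays exo to the heterodiene, which puts ring B endo and should give the cis lactone 30 with C3 S and C4 S. C3 is controlled by thermodynamics: its hydrogen is benzylic and alpha to the lactone carbonyl, a hindered trialkylamine buffered by its own salts is not relied on to move it, and DBU after removal of the salts should equilibrate 30 to the trans lactone 31 (C3 R), in which rings B and D lie anti, while C4 has no acidic hydrogen and is kept. The step needs chemoselectivity for sulfinate loss over O-acylation of the ring A phenoxide, and this is secured by the C7 benzyloxy group para to C4a and by the ortho methoxy and para benzyloxy groups of ring D, which all stabilise 29, and by using no t-BuCOCl beyond what 27 consumes. The lower stereocentre is insulated from C4 by ring D and should not bias the addition, but it turns any leak in facial selectivity into a diastereomer that chromatography can remove.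

**Step 19**
Reactants: 31 the trans lactone
Product: 32 (2R,3S)-2-(2-benzyloxy-4,5-dimethoxyphenyl)-3-(4-benzyloxy-2-hydroxyphenyl)-3-{4-benzyloxy-5-[(3R)-7-benzyloxychroman-3-yl]-2-methoxyphenyl}propan-1-ol
Conditions: LiAlH4, THF, 0 °C
Reagents that add atoms: none
Why: Hydride reduction of the aryl lactone to the primary alcohol with release of the ring A phenoxide, faster than enolisation and in any case on the thermodynamically preferred C3 epimer.

**Step 20**
Reactants: 32 the phenol alcohol
Product: 33 (3R,4S)-7-benzyloxy-3-(2-benzyloxy-4,5-dimethoxyphenyl)-4-{4-benzyloxy-5-[(3R)-7-benzyloxychroman-3-yl]-2-methoxyphenyl}chroman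
Conditions: PPh3, DIAD, THF, 0 °C to rt
Reagents that add atoms: none
Why: Intramolecular Mitsunobu etherification, in which O1 is the only free phenol and C2 the only alcohol, so the 6-exo-tet closure rebuilds ring C without touching C3 or C4.

**Step 21**
Reactants: 33 the tetrabenzyl ether
Product: 34 CNP0217096.1: (3R,4S)-3-(2-hydroxy-4,5-dimethoxyphenyl)-4-{4-hydroxy-5-[(3R)-7-hydroxychroman-3-yl]-2-methoxyphenyl}chroman-7-ol
Conditions: H2 (1 atm), Pd/C (10 wt % Pd), EtOAc/MeOH, rt
Reagents that add atoms: none
Why: Hydrogenolysis of four benzyl aryl ethers over palladium; the chroman C–O bonds are alkyl aryl ethers and the C4 methine has only C–C bonds, so nothing else is cleaved.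

**Compound list**
1 | 2,4-dihydroxybenzaldehyde | O=Cc1ccc(O)cc1O | starting material
2 | 4-benzyloxy-2-hydroxybenzaldehyde | O=Cc1ccc(OCc2ccccc2)cc1O | intermediate
3 | 2-allyloxy-4-benzyloxybenzaldehyde | O=Cc1ccc(OCc2ccccc2)cc1OCC=C | intermediate
4 | (2-allyloxy-4-benzyloxyphenyl)methanol | OCc1ccc(OCc2ccccc2)cc1OCC=C | intermediate
5 | 2-allyloxy-4-benzyloxybenzyl bromide | BrCc1ccc(OCc2ccccc2)cc1OCC=C | intermediate
6 | 5-bromo-2-hydroxy-4-methoxybenzaldehyde | COc1cc(O)c(C=O)cc1Br | starting material
7 | 2-benzyloxy-5-bromo-4-methoxybenzaldehyde | COc1cc(OCc2ccccc2)c(C=O)cc1Br | intermediate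
8 | N-[2-(2-benzyloxy-5-bromo-4-methoxyphenyl)-1-(4-methylphenylsulfonyl)ethenyl]formamide | COc1cc(OCc2ccccc2)c(C=C(NC=O)S(=O)(=O)c2ccc(C)cc2)cc1Br | intermediate
9 | 2-(2-benzyloxy-5-bromo-4-methoxyphenyl)acetonitrile | COc1cc(OCc2ccccc2)c(CC#N)cc1Br | intermediate
10 | 2-(2-benzyloxy-5-bromo-4-methoxyphenyl)acetic acid | COc1cc(OCc2ccccc2)c(CC(=O)O)cc1Br | intermediate
11 | (R)-4-benzyloxazolidin-2-one | O=C1N[C@H](Cc2ccccc2)CO1 | starting material
12 | 2-(2-benzyloxy-5-bromo-4-methoxyphenyl)acetic pivalic anhydride | COc1cc(OCc2ccccc2)c(CC(=O)OC(=O)C(C)(C)C)cc1Br | intermediate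
13 | (4R)-4-benzyl-3-[2-(2-benzyloxy-5-bromo-4-methoxyphenyl)acetyl]oxazolidin-2-one | COc1cc(OCc2ccccc2)c(CC(=O)N2[C@H](Cc3ccccc3)COC2=O)cc1Br | intermediate
14 | sodium Z enolate of 13 | COc1cc(OCc2ccccc2)c(/C=C(\[O-])N2[C@H](Cc3ccccc3)COC2=O)cc1Br.[Na+] | intermediate
15 | (4R)-4-benzyl-3-[(2R)-3-(2-allyloxy-4-benzyloxyphenyl)-2-(2-benzyloxy-5-bromo-4-methoxyphenyl)propanoyl]oxazolidin-2-one | COc1cc(OCc2ccccc2)c([C@@H](Cc2ccc(OCc3ccccc3)cc2OCC=C)C(=O)N2[C@H](Cc3ccccc3)COC2=O)cc1Br | intermediate
16 | (2R)-3-(2-allyloxy-4-benzyloxyphenyl)-2-(2-benzyloxy-5-bromo-4-methoxyphenyl)propan-1-ol | COc1cc(OCc2ccccc2)c([C@@H](Cc2ccc(OCc3ccccc3)cc2OCC=C)CO)cc1Br | intermediate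
17 | 5-benzyloxy-2-[(2R)-2-(2-benzyloxy-5-bromo-4-methoxyphenyl)-3-hydroxypropyl]phenol | COc1cc(OCc2ccccc2)c([C@@H](Cc2ccc(OCc3ccccc3)cc2O)CO)cc1Br | intermediate
18 | (3R)-7-benzyloxy-3-(2-benzyloxy-5-bromo-4-methoxyphenyl)chroman | COc1cc(OCc2ccccc2)c([C@@H]2COc3cc(OCc4ccccc4)ccc3C2)cc1Br | intermediate
19 | D5 aryllithium of 18 | COc1cc(OCc2ccccc2)c([C@@H]2COc3cc(OCc4ccccc4)ccc3C2)cc1[Li] | intermediate
20 | (2-allyloxy-4-benzyloxyphenyl){4-benzyloxy-5-[(3R)-7-benzyloxychroman-3-yl]-2-methoxyphenyl}methanol, both carbinol epimers | COc1cc(OCc2ccccc2)c([C@@H]2COc3cc(OCc4ccccc4)ccc3C2)cc1C(O)c1ccc(OCc2ccccc2)cc1OCC=C | intermediate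
21 | O-allyl ether of 22, both sulfone epimers | COc1cc(OCc2ccccc2)c([C@@H]2COc3cc(OCc4ccccc4)ccc3C2)cc1C(c1ccc(OCc2ccccc2)cc1OCC=C)S(=O)(=O)c1ccc(C)cc1 | intermediate
22 | fragment 1: 5-benzyloxy-2-[{4-benzyloxy-5-[(3R)-7-benzyloxychroman-3-yl]-2-methoxyphenyl}(4-methylphenylsulfonyl)methyl]phenol, both sulfone epimers | COc1cc(OCc2ccccc2)c([C@@H]2COc3cc(OCc4ccccc4)ccc3C2)cc1C(c1ccc(OCc2ccccc2)cc1O)S(=O)(=O)c1ccc(C)cc1 | intermediate
23 | 2-hydroxy-4,5-dimethoxybenzaldehyde | COc1cc(O)c(C=O)cc1OC | starting material
24 | 2-benzyloxy-4,5-dimethoxybenzaldehyde | COc1cc(OCc2ccccc2)c(C=O)cc1OC | intermediate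
25 | N-[2-(2-benzyloxy-4,5-dimethoxyphenyl)-1-(4-methylphenylsulfonyl)ethenyl]formamide | COc1cc(OCc2ccccc2)c(C=C(NC=O)S(=O)(=O)c2ccc(C)cc2)cc1OC | intermediate
26 | 2-(2-benzyloxy-4,5-dimethoxyphenyl)acetonitrile | COc1cc(OCc2ccccc2)c(CC#N)cc1OC | intermediate
27 | fragment 2: 2-(2-benzyloxy-4,5-dimethoxyphenyl)acetic acid | COc1cc(OCc2ccccc2)c(CC(=O)O)cc1OC | intermediate
28 | 2-(2-benzyloxy-4,5-dimethoxyphenyl)acetic pivalic anhydride | COc1cc(OCc2ccccc2)c(CC(=O)OC(=O)C(C)(C)C)cc1OC | intermediate
29 | (6E)-3-benzyloxy-6-{4-benzyloxy-5-[(3R)-7-benzyloxychroman-3-yl]-2-methoxybenzylidene}cyclohexa-2,4-dien-1-one | O=C1C=C(OCc2ccccc2)C=C/C1=C\c1cc([C@@H]2COc3cc(OCc4ccccc4)ccc3C2)c(OCc2ccccc2)cc1OC | intermediate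
30 | (3S,4S) cis lactone, C3 epimer of 31 | COc1cc(OCc5ccccc5)c([C@H]2C(=O)Oc3cc(OCc5ccccc5)ccc3[C@H]2c2cc([C@@H]3COc4cc(OCc5ccccc5)ccc4C3)c(OCc5ccccc5)cc2OC)cc1OC | intermediate
31 | (3R,4S)-7-benzyloxy-3-(2-benzyloxy-4,5-dimethoxyphenyl)-4-{4-benzyloxy-5-[(3R)-7-benzyloxychroman-3-yl]-2-methoxyphenyl}chroman-2-one | COc1cc(OCc5ccccc5)c([C@@H]2C(=O)Oc3cc(OCc5ccccc5)ccc3[C@H]2c2cc([C@@H]3COc4cc(OCc5ccccc5)ccc4C3)c(OCc5ccccc5)cc2OC)cc1OC | intermediate
32 | (2R,3S)-2-(2-benzyloxy-4,5-dimethoxyphenyl)-3-(4-benzyloxy-2-hydroxyphenyl)-3-{4-benzyloxy-5-[(3R)-7-benzyloxychroman-3-yl]-2-methoxyphenyl}propan-1-ol | COc1cc(OCc5ccccc5)c([C@H](CO)[C@@H](c3ccc(OCc5ccccc5)cc3O)c2cc([C@@H]3COc4cc(OCc5ccccc5)ccc4C3)c(OCc5ccccc5)cc2OC)cc1OC | intermediate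
33 | (3R,4S)-7-benzyloxy-3-(2-benzyloxy-4,5-dimethoxyphenyl)-4-{4-benzyloxy-5-[(3R)-7-benzyloxychroman-3-yl]-2-methoxyphenyl}chroman | COc1cc(OCc5ccccc5)c([C@@H]2COc3cc(OCc5ccccc5)ccc3[C@H]2c2cc([C@@H]3COc4cc(OCc5ccccc5)ccc4C3)c(OCc5ccccc5)cc2OC)cc1OC | intermediate
34 | CNP0217096.1: (3R,4S)-3-(2-hydroxy-4,5-dimethoxyphenyl)-4-{4-hydroxy-5-[(3R)-7-hydroxychroman-3-yl]-2-methoxyphenyl}chroman-7-ol | COc1cc(O)c([C@@H]2COc3cc(O)ccc3[C@H]2c2cc([C@@H]3COc4cc(O)ccc4C3)c(O)cc2OC)cc1OC | target

**Total step count:** 21
**Longest linear sequence:** 14 steps (6 to 34 through steps 5–14 and 18–21). The branch from 1 through steps 1–4, 9–14 and 18–21 is equally long.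

**Steps most likely to fail**

**Step 18.**
- What may go wrong: leakage between the cis and trans modes of approach, which after equilibration of C3 appears as loss of facial selectivity at C4. The ring A phenoxide may also be O-acylated before sulfinate is lost.
- Fallback: stereocontrol is moved from the catalyst to the stereocentre already present.
- Setting out from 22 and 27, anhydride 28 is formed as before. The annulation is run with the achiral isothiourea 3,4-dihydro-2H-pyrimido[2,1-b]benzothiazole. Quinone methide 29 is generated beforehand from 22 and iPr2NEt in a separate flask, so that little phenoxide meets the acyl donor.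
- This should give 30 together with the cis (3R,4R) lactone diastereomer F1. DBU should turn the pair into 31 and the trans (3S,4R) lactone diastereomer F2.
- Lower C3 is R in both, so 31 and F2 are diastereomers and are separated by chromatography or crystallisation. The route is rejoined at 31.

**Step 9.**
- What may go wrong: self-condensation and hydrolysis of the donor-rich bromide 5 before the hindered arylacetyl enolate captures it, and breakdown of enolate 14 to a ketene on warming.
- Fallback: the same C–C bond is made by an aldol addition to the stable aldehyde 3, and the benzylic oxygen is removed afterwards.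
- The boron aldol reaction uses the enolate face opposite to the one open in the chelated alkylation, so the S auxiliary is needed.
- Setting out from acid 10, anhydride 12 is formed as in step 8 and treated with (S)-4-benzyloxazolidin-2-one and LiCl to give the (4S) arylacetyl imide F3.
- Bu2BOTf and Et3N, then 3, in CH2Cl2 at −78 to 0 °C should give the Evans syn aldol adduct F4.
- Ionic reduction with Et3SiH and CF3CO2H in CH2Cl2 at −20 °C runs through the benzylic cation stabilised by the ortho and para oxygens. It should give the (4S,2R) benzylated imide F5.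
- LiBH4 as in step 10 then releases the S auxiliary and gives 16, where the route is rejoined.

**Step 14.**
- What may go wrong: the acid-generated diarylmethyl cation alkylates a donor ring of a second molecule instead of taking up sulfinate, or the product loses sulfinate during isolation.
- Fallback: the two events are separated and their order is reversed, so that sulfinate enters by conjugate addition to the quinone methide and not through a free cation.
- Setting out from 20, Pd(PPh3)4 and morpholine in THF as in step 11 should give the phenol carbinol F6.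
- Warming F6 with p-TolSO2Na in aqueous ethanol buffered with AcOH lets the ortho-hydroxybenzhydrol lose water to 29, which sulfinate traps. Sulfone 22 should crystallise from the medium, and the route is rejoined at 22.

**Further compounds**
F1 | step 18 | (3R,4R)-7-benzyloxy-3-(2-benzyloxy-4,5-dimethoxyphenyl)-4-{4-benzyloxy-5-[(3R)-7-benzyloxychroman-3-yl]-2-methoxyphenyl}chroman-2-one | COc1cc(OCc5ccccc5)c([C@@H]2C(=O)Oc3cc(OCc5ccccc5)ccc3[C@@H]2c2cc([C@@H]3COc4cc(OCc5ccccc5)ccc4C3)c(OCc5ccccc5)cc2OC)cc1OC
F2 | step 18 | (3S,4R)-7-benzyloxy-3-(2-benzyloxy-4,5-dimethoxyphenyl)-4-{4-benzyloxy-5-[(3R)-7-benzyloxychroman-3-yl]-2-methoxyphenyl}chroman-2-one | COc1cc(OCc5ccccc5)c([C@H]2C(=O)Oc3cc(OCc5ccccc5)ccc3[C@@H]2c2cc([C@@H]3COc4cc(OCc5ccccc5)ccc4C3)c(OCc5ccccc5)cc2OC)cc1OC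
F3 | step 9 | (4S)-4-benzyl-3-[2-(2-benzyloxy-5-bromo-4-methoxyphenyl)acetyl]oxazolidin-2-one | COc1cc(OCc2ccccc2)c(CC(=O)N2[C@@H](Cc3ccccc3)COC2=O)cc1Br
F4 | step 9 | (4S)-4-benzyl-3-[(2S,3S)-3-(2-allyloxy-4-benzyloxyphenyl)-2-(2-benzyloxy-5-bromo-4-methoxyphenyl)-3-hydroxypropanoyl]oxazolidin-2-one | COc1cc(OCc2ccccc2)c([C@@H]([C@H](O)c2ccc(OCc3ccccc3)cc2OCC=C)C(=O)N2[C@@H](Cc3ccccc3)COC2=O)cc1Br
F5 | step 9 | (4S)-4-benzyl-3-[(2R)-3-(2-allyloxy-4-benzyloxyphenyl)-2-(2-benzyloxy-5-bromo-4-methoxyphenyl)propanoyl]oxazolidin-2-one | COc1cc(OCc2ccccc2)c([C@@H](Cc2ccc(OCc3ccccc3)cc2OCC=C)C(=O)N2[C@@H](Cc3ccccc3)COC2=O)cc1Br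
F6 | step 14 | 5-benzyloxy-2-[{4-benzyloxy-5-[(3R)-7-benzyloxychroman-3-yl]-2-methoxyphenyl}(hydroxy)methyl]phenol, both carbinol epimers | COc1cc(OCc2ccccc2)c([C@@H]2COc3cc(OCc4ccccc4)ccc3C2)cc1C(O)c1ccc(OCc2ccccc2)cc1O
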